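1. the species that holds most of what was charged as substrate, at 2.5 h (target / isomer of the product B / isomer of the product A / substrate)
2. the largest share itself, whichever of these holds it, in percent of the substrate charged

| setting | Saturday's | Monday's | flask |
|---|---|---|---|
| substrate | 0.034 M | 0.075 M | 0.050 M |
| remark | run made earlier | run made earlier |  |
| time |  |  | 2.5 h |

| run | time / min | isomer of the product B / % | substrate / % | isomer of the product A / % | target / % |
|---|---|---|---|---|---|
| Saturday's | 8.00 | 0.5 | 45.5 | 2.2 | 51.0 |
| Saturday's | 15.0 | 3.4 | 35.9 | 5.2 | 57.1 |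
| Saturday's | 40.0 | 6.6 | 27.9 | 12.6 | 53.2 |
| Saturday's | 90.0 | 14.5 | 24.9 | 12.9 | 47.5 |
| Monday's | 25.0 | 3.2 | 29.0 | 6.9 | 56.9 |
| Monday's | 50.0 | 9.4 | 27.0 | 13.0 | 52.0 |
| Monday's | 60.0 | 9.2 | 27.6 | 12.3 | 50.9 |
| Monday's | 90.0 | 16.3 | 25.5 | 15.2 | 45.8 |

(readings scatter by 1 percentage point)

- a reading or a percentage of target counts all its forms, free or not

**Two charges.** The small charge of Saturday's run and the larger one of Monday's stood 1.8 percentage points apart in isomer of the product B at 90.0 min, close to a reading's scatter of 1 point, so I read the flask at 0.050 M off the same curves.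

**First chain.** I called everything other than isomer of the product B the pool, the resting state of the charge, and in Saturday's run it shrank from 40.0 min to 90.0 min at 0.00177 min⁻¹. Target made up 57.0% of the pool at the first of those times and 55.6% at the second, so I held that share steady. Carried on to 2.5 h, the pool came to 76.9%, which put target at 42.8%.

**Weak link.** That slope rested on two readings of one run, so I added Monday's span from 50.0 min to 90.0 min, which gave 0.00198 min⁻¹. The mean of the two slopes, 0.00187 min⁻¹, gave the pool half-life, the time in which the pool halves at that slope, 6.16 h. With both runs' readings at 90.0 min, the pool reached 75.6% and target 41.7%, more than the 24.4% of isomer of the product B, and I committed to that.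

**The result.** The forecast, which called isomer of the product B “the slow drain from A”, gave target at 41%, and the flask held target at 41.8%.

    substrate ⇌ target (K = 1.90, k = 0.140 min⁻¹)
    target ⇌ isomer of the product A (K = 0.330, k = 0.0110 min⁻¹)
    isomer of the product A ⇌ isomer of the product B (K = 7.40, k = 0.0100 min⁻¹)
    isomer of the product B ⇌ substrate (k = 6.10 × 10⁻⁴ min⁻¹)
    crystals ⇌ target, rate k5*(cs5 - [target]) while solid is left; crystals form when [target] > cs5 (solubility = 42.0 mM, k = 1.80 min⁻¹)

**Two clocks.** In the flask, 2.5 h was 0.406 of a pool half-life, while half of the turnover of substrate to target was done by 0.0564 h, far sooner than 6.16 h; c(target) stood at 28.6 mM at 0.250 h, below 42 mM, and crystals at 0%. Counted on at that half-life from the flask's 75.5% of pool at 2.5 h, the pool of the neighbouring flask read at 10 h came to 32.5%, yet that flask held 48.4% of pool, with isomer of the product B first at 51.6%.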